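**Plan**

- Retrosynthesis: after the three O–Si bonds, the C2–C3 bond of ring C is cut. This cut is open because C2 holds a hydrogen that is benzylic to ring B and alpha to O1, and that hydrogen lies within reach of the C3 carbonyl oxygen once C3 and C4 form a 1,2-dicarbonyl on C4a of ring A.
- The achiral aryl glyoxal is cut further at C3 (oxidation level, back to an acetyl group), at the O1–CH2 ether bond (ring A phenol plus silylated vanillyl alcohol) and at the C6–prenyl bond (para-Claisen/Cope shift of an O-prenyl ether).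
- Forward: rings A and B are bought as 1-(2,4,6-trihydroxyphenyl)ethanone and vanillin. Ring A is silylated, O-prenylated and rearranged, joined to ring B through O1, and its acetyl group is oxidised to the glyoxal.
- Ring C is the only ring that is built: light moves the C2 hydrogen to the C3 oxygen and the 1,6-biradical closes C2–C3.
- Stereochemistry: both centres arise in that closure, C3 (R) under a scandium–PyBOX complex on the dicarbonyl and C2 (R) trans to it. Buffered fluoride then frees the phenols without enolising C3.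

Key step: step 9

Assumption: 1-(2,4,6-trihydroxyphenyl)ethanone is bought as the C-acetylated form of phloroglucinol, and since the sense of induction of the PyBOX ligand cannot be known in advance, step 9 uses whichever antipode leaves the Re face of C3 open.

**Route**

Step 1
Reactants: 1 1-(2,4,6-trihydroxyphenyl)ethanone
Product: 2 1-[2-hydroxy-4,6-bis(triisopropylsilyloxy)phenyl]ethanone
Conditions: TIPSCl (2.2 equiv), imidazole, DMF, 0 °C to rt
Reagents that add atoms: triisopropylsilyl chloride, CC(C)[Si](Cl)(C(C)C)C(C)C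
Why: Phenol silylation: the para hydroxyl and one ortho hydroxyl should react, whereas the last ortho hydroxyl is tied to the acetyl oxygen by a hydrogen bond and is too hindered for a third TIPS group, and TIPS is preferred to TBS on ring A because it withstands carbonate, 200 °C and an adjacent enolate.

Step 2
Reactants: 2 1-[2-hydroxy-4,6-bis(triisopropylsilyloxy)phenyl]ethanone; 3 1-bromo-3-methylbut-2-ene
Product: 4 1-[2-(3-methylbut-2-enyloxy)-4,6-bis(triisopropylsilyloxy)phenyl]ethanone
Conditions: K2CO3, acetone, reflux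
Reagents that add atoms: none
Why: Williamson ether synthesis: K2CO3 deprotonates the chelated phenol and the phenoxide is O-alkylated by the allylic bromide in acetone, conditions that aryl TIPS ethers tolerate.

Step 3
Reactants: 4 1-[2-(3-methylbut-2-enyloxy)-4,6-bis(triisopropylsilyloxy)phenyl]ethanone
Product: 7 1-[6-hydroxy-3-(3-methylbut-2-enyl)-2,4-bis(triisopropylsilyloxy)phenyl]ethanone, via ortho dienone 5 (not isolated), via para dienone 6 (not isolated)
Conditions: N,N-diethylaniline, 200 °C, argon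
Reagents that add atoms: none
Why: Aromatic Claisen rearrangement followed by Cope rearrangement (para-Claisen): the first [3,3] shift gives ortho dienone 5, whose 1,1-dimethylallyl group should move on by a second [3,3] shift faster than 5 enolises in the aprotic amine, so the prenyl group arrives un-inverted on the carbon between the two silyloxy groups (the later C6) and tautomerism of 6 frees the hydroxyl that becomes O1.

Step 4
Reactants: 8 vanillin (4-hydroxy-3-methoxybenzaldehyde)
Product: 9 4-(tert-butyldimethylsilyloxy)-3-methoxybenzaldehyde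
Conditions: TBSCl, imidazole, CH2Cl2, rt
Reagents that add atoms: tert-butyldimethylsilyl chloride, CC(C)(C)[Si](C)(C)Cl
Why: Phenol silylation of vanillin, needed so that the 4-oxygen survives the Mitsunobu and enolate steps and later supports the C2 radical as a donor.

Step 5
Reactants: 9 4-(tert-butyldimethylsilyloxy)-3-methoxybenzaldehyde
Product: 10 [4-(tert-butyldimethylsilyloxy)-3-methoxyphenyl]methanol
Conditions: NaBH4, MeOH, 0 °C
Reagents that add atoms: none
Why: NaBH4 reduction of the aryl aldehyde to the benzylic alcohol at 0 °C, which leaves the aryl silyl ether untouched.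

Step 6
Reactants: 7 1-[6-hydroxy-3-(3-methylbut-2-enyl)-2,4-bis(triisopropylsilyloxy)phenyl]ethanone; 10 [4-(tert-butyldimethylsilyloxy)-3-methoxyphenyl]methanol
Product: 11 1-[6-{[4-(tert-butyldimethylsilyloxy)-3-methoxyphenyl]methoxy}-3-(3-methylbut-2-enyl)-2,4-bis(triisopropylsilyloxy)phenyl]ethanone
Conditions: PPh3, DIAD, THF, 0 °C to rt
Reagents that add atoms: none
Why: Mitsunobu etherification: the hydrogen-bonded phenol of 7 is acidic enough to be alkylated by the activated primary benzylic alcohol under neutral conditions, which avoids both carbonate and the unstable 4-silyloxybenzyl halide.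

Step 7
Reactants: 11 1-[6-{[4-(tert-butyldimethylsilyloxy)-3-methoxyphenyl]methoxy}-3-(3-methylbut-2-enyl)-2,4-bis(triisopropylsilyloxy)phenyl]ethanone
Product: 13 1-[6-{[4-(tert-butyldimethylsilyloxy)-3-methoxyphenyl]methoxy}-3-(3-methylbut-2-enyl)-2,4-bis(triisopropylsilyloxy)phenyl]-2-hydroxyethanone, via potassium enolate 12 (not isolated)
Conditions: KN(SiMe3)2, THF, −78 °C; 3-phenyl-2-(phenylsulfonyl)oxaziridine, −78 °C; AcOH quench at −78 °C
Reagents that add atoms: 3-phenyl-2-(phenylsulfonyl)oxaziridine, O=S(=O)(c1ccccc1)N1OC1c1ccccc1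
Why: Enolate oxidation with a Davis oxaziridine: the methyl group is the only enolisable site, the potassium enolate takes the electrophilic oxygen at carbon while the prenyl alkene is inert at −78 °C, and the cold acetic acid quench protonates the alkoxide before a silyl group can migrate.

Step 8
Reactants: 13 1-[6-{[4-(tert-butyldimethylsilyloxy)-3-methoxyphenyl]methoxy}-3-(3-methylbut-2-enyl)-2,4-bis(triisopropylsilyloxy)phenyl]-2-hydroxyethanone
Product: 14 2-[6-{[4-(tert-butyldimethylsilyloxy)-3-methoxyphenyl]methoxy}-3-(3-methylbut-2-enyl)-2,4-bis(triisopropylsilyloxy)phenyl]-2-oxoacetaldehyde (achiral)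
Conditions: Dess–Martin periodinane, CH2Cl2, 0 °C to rt; pentane, filtration through Celite, toluene azeotrope (no aqueous work-up)
Reagents that add atoms: none
Why: Dess–Martin oxidation of the primary alpha-ketol to the alpha-keto aldehyde under neutral, water-free conditions, so that the glyoxal is obtained unhydrated and the alkene, silyl ethers and benzyl ether are spared.

Step 9
Reactants: 14 2-[6-{[4-(tert-butyldimethylsilyloxy)-3-methoxyphenyl]methoxy}-3-(3-methylbut-2-enyl)-2,4-bis(triisopropylsilyloxy)phenyl]-2-oxoacetaldehyde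
Product: 15 (2R,3R)-2-[4-(tert-butyldimethylsilyloxy)-3-methoxyphenyl]-3-hydroxy-6-(3-methylbut-2-enyl)-5,7-bis(triisopropylsilyloxy)-2,3-dihydrochromen-4-one
Conditions: Sc(OTf)3 (20 mol %), tBu-PyBOX (2,6-bis[4-tert-butyl-4,5-dihydrooxazol-2-yl]pyridine, 24 mol %) of the appropriate hand for 3R, 4 Å molecular sieves, CH2Cl2 (0.005 M), 455 nm LED, −40 °C, argon
Reagents that add atoms: none
Why: Proposed new method: the scandium chelate of the 1,2-dicarbonyl absorbs to the red of free 14 and, once excited, should take a hydrogen atom from the O1–CH2 group onto the C3 oxygen (as electron then proton, since the carbonyl lone pairs are held by the metal and the vanillyl ring is a good donor), which gives a scandium-bound ketyl at C3 and an oxygen- and aryl-stabilised radical at C2. The closest known reaction type is the uncatalysed Norrish–Yang photocyclisation of ortho-alkoxyaryl and ortho-alkylaryl 1,2-diketones through the remote carbonyl to 3-hydroxychromanones and 2-hydroxyindanones; what is new is the aldehyde terminus and control by a chiral Lewis acid. Ring C closes by recombination of the 1,6-biradical, a six-membered radical–radical closure that forms C2–C3 and leaves C4 as the ketone. C3 is set by the PyBOX ligand, which must leave open the Re face of the chelated ketyl (OH > C4 > H) for 3R, and C2 is set relative to C3 because the aryl group takes the pseudo-equatorial place trans to the metal-bearing oxygen in the half-chair closure, which is 2R. The step needs C2–H over every other hydrogen and C3 over C4 as the bonding site: C2–H is the only hydrogen within reach that is both benzylic and alpha to oxygen, the silyl ethers on O5 and O7 offer none and the prenyl CH2 sits meta to the glyoxal, while bonding at C4 would make a crowded quaternary centre in a five-membered ring.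

Step 10
Reactants: 15 (2R,3R)-2-[4-(tert-butyldimethylsilyloxy)-3-methoxyphenyl]-3-hydroxy-6-(3-methylbut-2-enyl)-5,7-bis(triisopropylsilyloxy)-2,3-dihydrochromen-4-one
Product: 16 (2R,3R)-3,5,7-trihydroxy-2-(4-hydroxy-3-methoxyphenyl)-6-(3-methylbut-2-enyl)-2,3-dihydrochromen-4-one
Conditions: Bu4NF, AcOH (1:1), THF, 0 °C to rt
Reagents that add atoms: none
Why: Fluoride cleavage of the three aryl silyl ethers, buffered with acetic acid so that no phenoxide or enolate forms at C3 and the prenyl group meets no strong acid; with the 4'-hydroxyl free, any cis isomer can still equilibrate at C2 to the trans compound while C3 stays fixed.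

**Compound list**

1 | 1-(2,4,6-trihydroxyphenyl)ethanone | CC(=O)c1c(O)cc(O)cc1O | starting material
2 | 1-[2-hydroxy-4,6-bis(triisopropylsilyloxy)phenyl]ethanone | CC(=O)c1c(O)cc(O[Si](C(C)C)(C(C)C)C(C)C)cc1O[Si](C(C)C)(C(C)C)C(C)C | intermediate
3 | 1-bromo-3-methylbut-2-ene | CC(C)=CCBr | starting material
4 | 1-[2-(3-methylbut-2-enyloxy)-4,6-bis(triisopropylsilyloxy)phenyl]ethanone | CC(=O)c1c(OCC=C(C)C)cc(O[Si](C(C)C)(C(C)C)C(C)C)cc1O[Si](C(C)C)(C(C)C)C(C)C | intermediate
5 | 2-acetyl-6-(2-methylbut-3-en-2-yl)-3,5-bis(triisopropylsilyloxy)cyclohexa-2,4-dien-1-one (ortho dienone, racemic) | CC(=O)C1=C(O[Si](C(C)C)(C(C)C)C(C)C)C=C(O[Si](C(C)C)(C(C)C)C(C)C)C(C(C)(C)C=C)C1=O | intermediate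
6 | 2-acetyl-4-(3-methylbut-2-enyl)-3,5-bis(triisopropylsilyloxy)cyclohexa-2,5-dien-1-one (para dienone, racemic) | CC(=O)C1=C(O[Si](C(C)C)(C(C)C)C(C)C)C(CC=C(C)C)C(O[Si](C(C)C)(C(C)C)C(C)C)=CC1=O | intermediate
7 | 1-[6-hydroxy-3-(3-methylbut-2-enyl)-2,4-bis(triisopropylsilyloxy)phenyl]ethanone | CC(=O)c1c(O)cc(O[Si](C(C)C)(C(C)C)C(C)C)c(CC=C(C)C)c1O[Si](C(C)C)(C(C)C)C(C)C | intermediate
8 | vanillin (4-hydroxy-3-methoxybenzaldehyde) | COc1cc(C=O)ccc1O | starting material
9 | 4-(tert-butyldimethylsilyloxy)-3-methoxybenzaldehyde | COc1cc(C=O)ccc1O[Si](C)(C)C(C)(C)C | intermediate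
10 | [4-(tert-butyldimethylsilyloxy)-3-methoxyphenyl]methanol | COc1cc(CO)ccc1O[Si](C)(C)C(C)(C)C | intermediate
11 | 1-[6-{[4-(tert-butyldimethylsilyloxy)-3-methoxyphenyl]methoxy}-3-(3-methylbut-2-enyl)-2,4-bis(triisopropylsilyloxy)phenyl]ethanone | CC(=O)c1c(OCc2ccc(O[Si](C)(C)C(C)(C)C)c(OC)c2)cc(O[Si](C(C)C)(C(C)C)C(C)C)c(CC=C(C)C)c1O[Si](C(C)C)(C(C)C)C(C)C | intermediate
12 | potassium enolate of 11 (potassium 1-arylethenolate) | [K+].C=C([O-])c1c(OCc2ccc(O[Si](C)(C)C(C)(C)C)c(OC)c2)cc(O[Si](C(C)C)(C(C)C)C(C)C)c(CC=C(C)C)c1O[Si](C(C)C)(C(C)C)C(C)C | intermediate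
13 | 1-[6-{[4-(tert-butyldimethylsilyloxy)-3-methoxyphenyl]methoxy}-3-(3-methylbut-2-enyl)-2,4-bis(triisopropylsilyloxy)phenyl]-2-hydroxyethanone | OCC(=O)c1c(OCc2ccc(O[Si](C)(C)C(C)(C)C)c(OC)c2)cc(O[Si](C(C)C)(C(C)C)C(C)C)c(CC=C(C)C)c1O[Si](C(C)C)(C(C)C)C(C)C | intermediate
14 | 2-[6-{[4-(tert-butyldimethylsilyloxy)-3-methoxyphenyl]methoxy}-3-(3-methylbut-2-enyl)-2,4-bis(triisopropylsilyloxy)phenyl]-2-oxoacetaldehyde (achiral) | O=CC(=O)c1c(OCc2ccc(O[Si](C)(C)C(C)(C)C)c(OC)c2)cc(O[Si](C(C)C)(C(C)C)C(C)C)c(CC=C(C)C)c1O[Si](C(C)C)(C(C)C)C(C)C | intermediate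
15 | (2R,3R)-2-[4-(tert-butyldimethylsilyloxy)-3-methoxyphenyl]-3-hydroxy-6-(3-methylbut-2-enyl)-5,7-bis(triisopropylsilyloxy)-2,3-dihydrochromen-4-one | COc1cc([C@H]2Oc3cc(O[Si](C(C)C)(C(C)C)C(C)C)c(CC=C(C)C)c(O[Si](C(C)C)(C(C)C)C(C)C)c3C(=O)[C@@H]2O)ccc1O[Si](C)(C)C(C)(C)C | intermediate
16 | (2R,3R)-3,5,7-trihydroxy-2-(4-hydroxy-3-methoxyphenyl)-6-(3-methylbut-2-enyl)-2,3-dihydrochromen-4-one | COc1cc([C@H]2Oc3cc(O)c(CC=C(C)C)c(O)c3C(=O)[C@@H]2O)ccc1O | target

**Step count and risks**

Total steps: 10. Longest linear sequence: 8 steps (1, 2, 3, 6, 7, 8, 9, 10).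

Step 9 (proposed new method).
- What may go wrong: closure with poor facial selectivity at the C3 ketyl, because unbound 14 is excited as well and closes without the ligand; heterolysis of the benzylic C–O bond under the Lewis acid; recombination at C4 to a five-membered ring; carbonyl-ene reaction between the glyoxal and a prenyl group of a second molecule.
- Fallback, known chemistry only, from 7 back to 15. The free hydroxyl of 7 is capped with MOMCl and iPr2NEt to give the MOM ether 1-[6-(methoxymethoxy)-3-(3-methylbut-2-enyl)-2,4-bis(triisopropylsilyloxy)phenyl]ethanone F1. Its lithium enolate (LiN(SiMe3)2, THF, −78 °C) should add to aldehyde 9 to give the aldol 3-[4-(tert-butyldimethylsilyloxy)-3-methoxyphenyl]-3-hydroxy-1-[6-(methoxymethoxy)-3-(3-methylbut-2-enyl)-2,4-bis(triisopropylsilyloxy)phenyl]propan-1-one F2. Pyridinium p-toluenesulfonate in warm toluene should dehydrate it to the (E)-chalcone F3. Juliá–Colonna epoxidation (poly-leucine of the handedness that gives the (2R,3S)-epoxide, poly-L-leucine for simple chalcones; urea–hydrogen peroxide, DBU, THF) should attack only the enone and give the (2R,3S)-epoxy ketone F4. Dilute HCl in MeOH/THF at rt then removes the MOM group, and the freed phenol opens the epoxide at the benzylic carbon with inversion. This returns to 15 with C3 taken from the epoxide and C2 from the ring opening.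

Step 7.
- What may go wrong: migration of the ortho silyl group to the enolate oxygen, addition of the enolate to the sulfonimine by-product, or further oxidation of the ketol.
- Fallback from 11 to 14 without an enolate and without 13. Condensation of 11 with tert-butoxybis(dimethylamino)methane in toluene at 80 °C should give the enaminone (E)-3-(dimethylamino)-1-[6-{[4-(tert-butyldimethylsilyloxy)-3-methoxyphenyl]methoxy}-3-(3-methylbut-2-enyl)-2,4-bis(triisopropylsilyloxy)phenyl]prop-2-en-1-one F5. NaIO4 in THF/water cleaves its electron-rich C=C bond, but not the prenyl alkene, to the glyoxal hydrate 2,2-dihydroxy-1-[6-{[4-(tert-butyldimethylsilyloxy)-3-methoxyphenyl]methoxy}-3-(3-methylbut-2-enyl)-2,4-bis(triisopropylsilyloxy)phenyl]ethanone F6. Azeotropic drying from toluene over molecular sieves converts F6 into 14.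

Step 3.
- What may go wrong: enolisation of the ortho dienone before the Cope shift, which would leave a reverse-prenyl group on the wrong carbon; loss of a silyl group at 200 °C.
- Fallback from 1 to 11 without any rearrangement. 1 is C-prenylated with 3 and DBU in THF to 1-[2,4,6-trihydroxy-3-(3-methylbut-2-enyl)phenyl]ethanone F7. One equivalent of TIPSCl with imidazole should silylate the non-chelated para hydroxyl to give 1-[2,6-dihydroxy-3-(3-methylbut-2-enyl)-4-(triisopropylsilyloxy)phenyl]ethanone F8. Mitsunobu reaction with 10 (PPh3, DIAD) should take the less hindered ortho hydroxyl, the one next to the ring hydrogen, and give 1-[6-{[4-(tert-butyldimethylsilyloxy)-3-methoxyphenyl]methoxy}-2-hydroxy-3-(3-methylbut-2-enyl)-4-(triisopropylsilyloxy)phenyl]ethanone F9. TIPSOTf with 2,6-lutidine silylates the last hydroxyl and returns to 11.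

**Further compounds**

F1 | step 9 | 1-[6-(methoxymethoxy)-3-(3-methylbut-2-enyl)-2,4-bis(triisopropylsilyloxy)phenyl]ethanone | CC(=O)c1c(OCOC)cc(O[Si](C(C)C)(C(C)C)C(C)C)c(CC=C(C)C)c1O[Si](C(C)C)(C(C)C)C(C)C
F2 | step 9 | 3-[4-(tert-butyldimethylsilyloxy)-3-methoxyphenyl]-3-hydroxy-1-[6-(methoxymethoxy)-3-(3-methylbut-2-enyl)-2,4-bis(triisopropylsilyloxy)phenyl]propan-1-one (racemic) | COc1cc(C(O)CC(=O)c2c(OCOC)cc(O[Si](C(C)C)(C(C)C)C(C)C)c(CC=C(C)C)c2O[Si](C(C)C)(C(C)C)C(C)C)ccc1O[Si](C)(C)C(C)(C)C
F3 | step 9 | (E)-3-[4-(tert-butyldimethylsilyloxy)-3-methoxyphenyl]-1-[6-(methoxymethoxy)-3-(3-methylbut-2-enyl)-2,4-bis(triisopropylsilyloxy)phenyl]prop-2-en-1-one | COc1cc(/C=C/C(=O)c2c(OCOC)cc(O[Si](C(C)C)(C(C)C)C(C)C)c(CC=C(C)C)c2O[Si](C(C)C)(C(C)C)C(C)C)ccc1O[Si](C)(C)C(C)(C)C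
F4 | step 9 | {(2R,3S)-3-[4-(tert-butyldimethylsilyloxy)-3-methoxyphenyl]oxiran-2-yl}[6-(methoxymethoxy)-3-(3-methylbut-2-enyl)-2,4-bis(triisopropylsilyloxy)phenyl]methanone | O=C(c1c(OCOC)cc(O[Si](C(C)C)(C(C)C)C(C)C)c(CC=C(C)C)c1O[Si](C(C)C)(C(C)C)C(C)C)[C@@H]2O[C@H]2c3ccc(O[Si](C)(C)C(C)(C)C)c(OC)c3
F5 | step 7 | (E)-3-(dimethylamino)-1-[6-{[4-(tert-butyldimethylsilyloxy)-3-methoxyphenyl]methoxy}-3-(3-methylbut-2-enyl)-2,4-bis(triisopropylsilyloxy)phenyl]prop-2-en-1-one | CN(C)/C=C/C(=O)c1c(OCc2ccc(O[Si](C)(C)C(C)(C)C)c(OC)c2)cc(O[Si](C(C)C)(C(C)C)C(C)C)c(CC=C(C)C)c1O[Si](C(C)C)(C(C)C)C(C)C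
F6 | step 7 | 2,2-dihydroxy-1-[6-{[4-(tert-butyldimethylsilyloxy)-3-methoxyphenyl]methoxy}-3-(3-methylbut-2-enyl)-2,4-bis(triisopropylsilyloxy)phenyl]ethanone | OC(O)C(=O)c1c(OCc2ccc(O[Si](C)(C)C(C)(C)C)c(OC)c2)cc(O[Si](C(C)C)(C(C)C)C(C)C)c(CC=C(C)C)c1O[Si](C(C)C)(C(C)C)C(C)C
F7 | step 3 | 1-[2,4,6-trihydroxy-3-(3-methylbut-2-enyl)phenyl]ethanone | CC(=O)c1c(O)cc(O)c(CC=C(C)C)c1O
F8 | step 3 | 1-[2,6-dihydroxy-3-(3-methylbut-2-enyl)-4-(triisopropylsilyloxy)phenyl]ethanone | CC(=O)c1c(O)cc(O[Si](C(C)C)(C(C)C)C(C)C)c(CC=C(C)C)c1O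
F9 | step 3 | 1-[6-{[4-(tert-butyldimethylsilyloxy)-3-methoxyphenyl]methoxy}-2-hydroxy-3-(3-methylbut-2-enyl)-4-(triisopropylsilyloxy)phenyl]ethanone | CC(=O)c1c(OCc2ccc(O[Si](C)(C)C(C)(C)C)c(OC)c2)cc(O[Si](C(C)C)(C(C)C)C(C)C)c(CC=C(C)C)c1O
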